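The meeting opened on an impossibility: the red and violet runs stop at 40.0 h, while the flasks asked about end later, at 3.0 d, 5.0 d and 6.0 d, so none of their end states stands in a table.

| flask | starting material | solid reagent | remark | time |
|---|---|---|---|---|
| red | 0.47 M | 0.40 equiv | run made earlier |  |
| violet | 0.47 M | 0.90 equiv | run made earlier |  |
| south-west | 0.47 M | 0.600 equiv |  | 3.0 d |
| west | 0.47 M | 0.600 equiv |  | 5.0 d |
| north-west | 0.47 M | 0.600 equiv |  | 6.0 d |

| run | time / h | side product / % | intermediate B / % | target / % | starting material / % |
|---|---|---|---|---|---|
| red | 5.00 | 5.0 | 0.4 | 0.3 | 90.2 |
| red | 15.0 | 20.7 | 3.4 | 0.1 | 71.6 |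
| red | 30.0 | 40.2 | 7.0 | 0.7 | 48.8 |
| red | 40.0 | 49.5 | 8.5 | 0.8 | 38.1 |
| violet | 10.0 | 12.4 | 1.4 | 0 | 80.6 |
| violet | 20.0 | 27.7 | 4.0 | 0 | 62.8 |
| violet | 30.0 | 40.2 | 7.3 | 0.3 | 48.4 |
| violet | 40.0 | 49.6 | 10.2 | 0.6 | 37.3 |

(scatter of a reading: 0.3 percentage points)

- solid, in amounts per volume of the solution: solid reagent
- at the start none of the solid reagent is in solution

- which of these there is most of at the end, counted by the starting material in it, south-west (target / starting material / side product / intermediate B)
- which of these there is most of at the end, counted by the starting material in it, west (target / starting material / side product / intermediate B)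
- which of these there is most of at the end, counted by the starting material in it, north-west (target / starting material / side product / intermediate B)
- how much there is at the end of the one of these that leads, in percent of the starting material charged: south-west
- how much there is at the end of the one of these that leads, in percent of the starting material charged: west
- how much there is at the end of the one of these that leads, in percent of the starting material charged: north-west

The first chemist proposed counting half-lives. Between 15.0 h and 40.0 h the red run fell from 71.6 % to 38.1 % of starting material, which she treated as a pseudo-first-order decay and reckoned at 27.5 h. This is the apparent half-life, the time in which the remaining starting material halves.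

The second chemist objected that the violet run holds 0.90 equiv of solid reagent against 0.40 equiv in the red run. But its readings from 20.0 h to 40.0 h give 26.6 h, so the meeting kept the red figure for 0.600 equiv, which lies between the two charges. South-west then spans 2.62 half-lives, west 4.37 and north-west 5.24, leaving 16.3 %, 4.84 % and 2.64 % of the starting material.

The third chemist added that the red run at 40.0 h held 49.5 % of side product against 61.9 % of starting material consumed, a share of 80.0 %. If that share holds, side product comes to 67.0 %, 76.1 % and 77.9 %. Even in south-west that is more than the starting material left or the largest remainder of the consumed share in any of these flasks, so the meeting named side product as leader.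

The forecast named side product for south-west, side product for west and side product for north-west, at 65 % (58 % to 71 %), 73 % (62 % to 81 %) and 75 % (62 % to 84 %), with the caution “It leads throughout unless it slowly drains or reverts”. For north-west its figure stands lower than the meeting's.

The flasks give side product at 67.0 %, side product at 76.3 % and side product at 78.0 %.

    starting material → intermediate A (k = 5.60 × 10⁻⁶ s⁻¹)
    solid reagent ⇌ partner, rate k2*(cs2 - [partner]) while solid is left; crystals form when [partner] > cs2 (solubility = 0.400 M, k = 8.20 × 10⁻⁶ s⁻¹)
    intermediate A → side product (k = 8.07 × 10⁻⁵ s⁻¹)
    starting material + partner → intermediate B (k = 8.94 × 10⁻⁶ L mol⁻¹ s⁻¹)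
    intermediate B → target (k = 1.45 × 10⁻⁶ s⁻¹)

Against the count from 27.5 h, the flasks hold 15 %, 4.3 % and 2.3 % of starting material where 16.3 %, 4.84 % and 2.64 % were reckoned. Among the settings tried, north-west's side product answers in the order time (2.7 points), then solid reagent (2.1 points), then starting material (1.5 points). A neighbour of west, charged at [starting material] = 0.19 M with the same equivalents and read at the same 5.0 d, counts the same 4.37 half-lives if 27.5 h is carried over, which gives 4.84 % left and 76.1 % of side product. That neighbour holds 6.20 % of starting material and 81.6 % of side product.

All runs are calculated with made-up constants, and the scatter is random.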